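In a one-step world, with solid substrate and reagent reacting first order in each, I expected the fraction of the charge turned into target after a given time, at small conversion and with the same reagent, to be the same for any charge. Monday and Tuesday started with the same reagent, so I held them against that.

| flask | solid substrate | reagent | remark | time |
|---|---|---|---|---|
| Monday's | 0.26 M | 0.18 M | run made earlier |  |
| Tuesday's | 2.3 M | 0.18 M | run made earlier |  |
| delta | 0.20 M | 0.180 M |  | 10 h |
| alpha | 0.40 M | 0.180 M |  | 10 h |
| zeta | 0.80 M | 0.180 M |  | 10 h |
| gamma | 1.5 M | 0.180 M |  | 10 h |

| run | time / h | target / % |
|---|---|---|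
| Monday's | 1.50 | 0.7 |
| Monday's | 3.00 | 2.0 |
| Monday's | 5.00 | 5.1 |
| Monday's | 6.00 | 6.2 |
| Monday's | 8.00 | 8.3 |
| Monday's | 10.0 | 10.7 |
| Tuesday's | 1.50 | 0 |
| Tuesday's | 3.00 | 0 |
| Tuesday's | 5.00 | 0.7 |
| Tuesday's | 6.00 | 0.3 |
| Tuesday's | 8.00 | 0.4 |
| Tuesday's | 10.0 | 1.6 |

(readings scatter by 0.5 percentage points)

- [target] at the end for delta, alpha, zeta, gamma, in this order
- the course of these numbers from the first flask to the last (rises, then falls / falls, then rises / rises all the way / hardly changes / falls all the way)

At 10.0 h Monday stood at 10.7% of its charge and Tuesday at 1.6%, far less, so the one-step world failed. I then multiplied each fraction by its charge, which gave 0.0278 M of target for Monday and 0.0368 M for Tuesday. The charges differ by a factor of 8.85, yet these two amounts, each a single scattered reading, differ by a factor of 1.32. That pointed to a constant rate, about the same on both charges, an apparent zero order in solid substrate. Integrating it takes one line: the fraction at time t is the rate times t, divided by the charge.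

The weak link was Tuesday's last reading, since on that charge a scatter of 0.5 percentage points is worth 0.012 M. So I drew a line through the origin and all the readings of each run. Monday gave 0.00268 M/h and Tuesday 0.00239 M/h, which stand 2.91 × 10⁻⁴ M/h apart, inside the 0.0008 M/h of Tuesday's line. I carried Monday's value as the make, the target formed per litre of solution and per hour, on average over that run. Over 10 h I reckoned from it 0.0268 M of target in delta, alpha, zeta and gamma alike, which would use 14.9% of the reagent.

The forecast reached the same figure: 0.027 M in every flask, so that the row hardly changes, on the ground that “nine times more solid gives the same absolute rate”.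

The flasks gave 0.0291 M, 0.0291 M, 0.0291 M and 0.0291 M: the row hardly changes.

    solid substrate ⇌ dissolved substrate, rate k1*(cs1 - [dissolved substrate]) while solid is left; crystals form when [dissolved substrate] > cs1 (solubility = 0.0780 M, k = 0.0510 /h)
    dissolved substrate + reagent ⇌ target (K = 190 /M, k = 3.30 /M/h)

In delta the relaxation half-life of the step between dissolved substrate with reagent and target, by that step alone and both ways together, was 1.28 h at 10.0 h, short against the 10 h of the run. Turned back into a fraction, the make gives delta 13.4% of its charge, where the flask held 14.6% as target. For gamma it gives 1.78%, where the flask held 1.94%.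

The earlier runs and the new flask come from a simulation from invented constants; the scatter is artificial.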